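Time came first: the flask, which is the south-east run followed further, may run 20 min, and its readings stop at 4.00 min.

| flask | left-handed substrate | right-handed substrate | reagent | free catalyst | impurity | remark | time |
|---|---|---|---|---|---|---|---|
| south-east | 0.089 M | 0.089 M | 0.178 M | 2.2 mM | 1.2 mM | the very flask that is asked about, followed so far |  |
| north | 0.060 M | 0.060 M | 0.178 M | 2.2 mM | 1.2 mM | run made earlier |  |
| flask | 0.089 M | 0.089 M | 0.178 M | 2.2 mM | 1.2 mM |  | 20 min |

- south-east (time / min: right-handed substrate / %, left-handed substrate / %, left-handed product / %): 0.250: 48.8, 49.0, 0.4; 0.667: 49.0, 48.6, 1.7; 1.50: 48.7, 46.5, 2.7; 4.00: 45.4, 42.4, 6.2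
- north (time / min: right-handed substrate / %, left-handed substrate / %, left-handed product / %): 2.00: 47.6, 46.3, 4.0; 4.00: 45.6, 41.8, 6.5; 6.00: 43.6, 38.4, 9.4; 8.00: 41.8, 35.6, 10.8

(readings scatter by 0.3 percentage points)

- free catalyst is single-handed; left-handed substrate and right-handed substrate are mirror images of each other, charged as a racemate, each of them at the stated concentration

1. whether the excess of right-handed substrate over left-handed substrate among what is left of the two reaches 99 % by 20 min (yes / no)
2. the highest excess of right-handed substrate over left-handed substrate among what is left of the two up to 20 min

I saw the left-handed substrate fall at 0.0412 /min in the south-east run, charged at 0.089 M, and at 0.0425 /min in the north run, charged at 0.060 M. So I treated each substrate as first order in itself, times a factor common to both. At any moment the two rates then stood as s·c(left-handed substrate)/c(right-handed substrate). The common factor cancelled, and the comparison drifted as the left-handed substrate thinned. Pooling the last readings of both runs, I reckoned: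

s = 1.83

This is the selectivity factor. If x is the share of its charge that the right-handed substrate keeps, the left-handed substrate keeps x^s, and:

excess = (x − x^s)/(x + x^s)

The rule put the excess wanted at x = 0.171 %. My ladder, read from the north run, had three rungs: the left-handed substrate's lifetime of 23.6 min, the right-handed substrate's of 44.7 min, and 285 min to reach that x. The time allowed was shorter than the left-handed substrate's lifetime. Holding that lifetime constant, I estimated x = 63.9 % for the flask at the time allowed, so I committed to no and an excess of 18.4 %.

The forecast said no and 16 %, lower than my figure, reasoning that “if the rate follows reagent, total substrate falls to only about 60% by 20 min”.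

The flask gave no and 14.5 %.

    reagent + free catalyst + left-handed substrate → free catalyst + left-handed product (k = 4.10 /M²/s)
    reagent + free catalyst + right-handed substrate → free catalyst + right-handed product (k = 2.30 /M²/s)
    free catalyst → spent catalyst B (k = 1.20 × 10⁻⁵ /s)
    free catalyst + impurity → spent catalyst A (k = 240 /M/s)
    left-handed product ⇌ right-handed product (k = 0.00900 /s)

At 20.0 min the flask's right-handed substrate kept 69 % of its charge, more than my 63.9 %, and the rule at that share gives 15.3 %. Two things together hold the excess there: the right-handed substrate reacts too, the excess being 35.3 % without that step, and the reading comes early, the excess being 52.4 % ten times later. Read at 50 min, the same flask keeps 49 % of its right-handed substrate; the rule gives 28.8 %, and the highest excess stored for that flask is 27.3 %.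

The data are simulated from invented constants; the scatter is artificial.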